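(The constants were set for the occasion; the rest is arithmetic.)

Slowness is the point of dispute here: how late does the making step let the intermediate arrive, while the loss step is already running?

in all of them: substrate 0.0020 M; time 1.0 min

|  | reagent |
|---|---|
| eta | 1.10 equiv |
| delta | 1.70 equiv |

    intermediate → product (k1 = 0.0142 /s)
    substrate + reagent → intermediate + released group (k2 = 25.4 /M/s)
    crystals ⇌ released group, rate k3*(cs3 - [released group]) while solid is left; crystals form when [released group] > cs3 (cs3 = 0.081 mM, k3 = 1.41 /s)

- which of these there is most of at the end, counted by the substrate in it, eta (substrate / intermediate / product)
- which of these there is most of at the end, counted by the substrate in it, delta (substrate / intermediate / product)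
- how much there is at the end of the one of these that leads, in percent of the substrate charged: eta
- how much there is at the end of the one of these that leads, in percent of the substrate charged: delta

- amounts and yields of released group count crystals too
- given per volume of solution although it is solid: crystals
- run time (eta): 1.0 min

Two views compete. The first says the making is quick, so the substrate is intermediate almost at once, the loss runs the full time, and both flasks end with 42.7% intermediate and the rest product, which puts product ahead.

The second view, which I hold, says the making is not quick enough for that. With reagent as charged, its rate is 0.0559 /s in eta and 0.0864 /s in delta, and in eta that is just 3.94 times the loss constant 0.0142 /s. The reagent is also being consumed, so I go round once more: the substrate used in the first round comes off the reagent, and I take the mean of the reagent at start and end. This gives 0.0314 /s for eta and 0.0611 /s for delta, the working rate: the making constant times that mean reagent, a pseudo-first-order rate w.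

With loss constant k, the share present as intermediate at time t is w/(w − k) × (e^(−kt) − e^(−wt)). That gives 50.1% for eta and 52.2% for delta. The leader in eta is intermediate, and the same holds in delta.

The forecast also names intermediate for eta and intermediate for delta, at 44.1% and 50%, and it sets the solid aside: “Crystals and the released group feed back into nothing”. Its eta figure is lower than mine.

The flask gives intermediate at 44.1% in eta and intermediate at 50.0% in delta, so the forecast stands and my eta figure ran high. At the end of delta, intermediate is made at 0.282 of the rate at which it is used up, so it is falling. The working rate gives an estimate of when intermediate tops out in delta: ln(w/k)/(w − k) comes to 0.519 min. Delta held 61.7% intermediate at 0.500 min, more than at the end.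

Now take delta with 4.20 equiv of reagent. The working rate becomes 0.188 /s, which gives 46.1% intermediate, close to the first view's 42.7%. The computed flask holds 46.2% intermediate and 53.8% product, so here product leads, the order the first view gave.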